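Everything rests on opening ring A (the benzenoid ring of the naphthoquinone) at C4a–C5 and C8–C8a. The step exploits the contiguous substitution of that ring: methyl-bearing C5, aroyl-bearing C6, oxygenated C7 and unsubstituted C8 map onto the chain of a 2-silyloxy-3-aroylpenta-1,3-diene, and the fusion carbons C4a and C8a are the two alkene carbons of a benzoquinone. One Diels–Alder reaction with 2-bromo-5-methoxy-1,4-benzoquinone, finished in the same flask by loss of HBr, enolisation and air oxidation, closes ring A with its full substitution pattern. The diene already carries the resorcinol ring (ring B) and the pyranone; it is reached from an arylacetic acid by pyranone annulation, ring acetylation, Claisen acylation, Knoevenagel condensation and enol silylation.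

Key step: step 9

Remark: the cycloaddition product holds four methyl ethers (two on ring B, one on the pyranone, one on the quinone) and one aryl silyl ether; the last two steps are planned for exactly these five groups.
Remark: the pyranone is completed before the aryl ketone is introduced, because an acetyl group ortho to a free arylacetic acid side chain would cyclise onto it.
Assumption: 1-bromo-2,4,5-trimethoxybenzene and 1-acetyl-1H-benzotriazole are taken as purchasable; the former fixes bromine and methoxy in the 2,5-relationship of the quinone in one step.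

Step 1
Reactants: 1 (3,5-dimethoxyphenyl)acetic acid; 2 the dioxinone 2,2,6-trimethyl-4H-1,3-dioxin-4-one
Product: 5 keto dioxinone 6-[3-(3,5-dimethoxyphenyl)-2-oxopropyl]-2,2-dimethyl-4H-1,3-dioxin-4-one, via acyl imidazole 3 (not isolated), via lithium dienolate 4 (not isolated)
Conditions: 1, 1,1'-carbonyldiimidazole, THF, 25 °C; separately 2 and LiN(SiMe3)2 (3.3 equiv each), THF, −78 °C; combine, −78 → −30 °C; 1 M HCl quench
Reagents that add atoms: none
Why: Crossed Claisen-type C-acylation in which the extended lithium enolate of the dioxinone attacks the N-acyl imidazole through its exocyclic γ-carbon, the excess enolate absorbing the acidic protons of released imidazole and of the new β-keto dioxinone.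

Step 2
Reactants: 5 keto dioxinone
Product: 7 hydroxypyranone 6-(3,5-dimethoxybenzyl)-4-hydroxy-2H-pyran-2-one, via acylketene 6 (not isolated)
Conditions: toluene, 110 °C
Reagents that add atoms: none
Why: Thermal retro-[4+2] loss of acetone unmasks an acylketene that is captured at once by the enol oxygen of the distal ketone, the standard dioxinone route to 6-substituted 4-hydroxy-2-pyranones.

Step 3
Reactants: 7 hydroxypyranone
Product: 8 methoxypyranone 6-(3,5-dimethoxybenzyl)-4-methoxy-2H-pyran-2-one
Conditions: Me2SO4, K2CO3, acetone, 25 → 50 °C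
Reagents that add atoms: dimethyl sulfate, COS(=O)(=O)OC
Why: Williamson-type O-alkylation of the vinylogous acid with a hard methylating agent under weak base should go to the 4-oxygen, masking the acidic hydroxyl and blocking acylation at pyranone C3 in the next step.

Step 4
Reactants: 8 methoxypyranone
Product: 9 aryl methyl ketone 6-(2-acetyl-3,5-dimethoxybenzyl)-4-methoxy-2H-pyran-2-one
Conditions: AcOH, (CF3CO)2O, H3PO4 (cat.), CH2Cl2, 0 °C → 25 °C
Reagents that add atoms: acetic acid, CC(=O)O
Why: Friedel–Crafts acylation by acetyl trifluoroacetate formed in the flask should take the ring B carbon next to the benzylic CH2, which is para to one methoxy and ortho to the other and less crowded than the carbon between the two methoxy groups, while the acid-complexed pyranone is far less nucleophilic.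

Step 5
Reactants: 9 aryl methyl ketone
Product: 10 diketone 1-{2,4-dimethoxy-6-[(4-methoxy-2-oxo-2H-pyran-6-yl)methyl]phenyl}butane-1,3-dione
Conditions: 1-acetyl-1H-benzotriazole, MgBr2·OEt2, i-Pr2NEt, CH2Cl2, 25 °C; 1 M HCl work-up
Reagents that add atoms: 1-acetyl-1H-benzotriazole, CC(=O)n1nnc2ccccc12
Why: Claisen-type C-acylation under soft enolisation, in which MgBr2 chelates the ketone with its ortho methoxy group so that the amine can remove a methyl proton and the magnesium enolate takes the acetyl group from the benzotriazolide, without a strong base that would deprotonate the methylene between ring B and the pyranone.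

Step 6
Reactants: 10 diketone; 11 acetaldehyde
Product: 12 ethylidene diketone (3Z)-3-{2,4-dimethoxy-6-[(4-methoxy-2-oxo-2H-pyran-6-yl)methyl]benzoyl}pent-3-en-2-one
Conditions: piperidine (cat.), AcOH (cat.), 4 Å MS, CH2Cl2, 0 °C → 25 °C, sealed flask
Reagents that add atoms: none
Why: Knoevenagel condensation through the iminium ion of acetaldehyde, where reversible amine addition should let the alkene settle with the new methyl cis to the twisted aroyl group and trans to the coplanar acetyl group, the (Z) isomer that places the methyl outward in the later diene.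

Step 7
Reactants: 12 ethylidene diketone
Product: 13 silyloxy diene (3Z)-2-(tert-butyldimethylsilyloxy)-3-{2,4-dimethoxy-6-[(4-methoxy-2-oxo-2H-pyran-6-yl)methyl]benzoyl}penta-1,3-diene
Conditions: TBSOTf, Et3N, CH2Cl2, −78 → 0 °C; cold aq. NaHCO3 work-up, used without chromatography
Reagents that add atoms: tert-butyldimethylsilyl trifluoromethanesulfonate, CC(C)(C)[Si](C)(C)OS(=O)(=O)C(F)(F)F
Why: Soft enolisation to a silyl enol ether, in which the unhindered acetyl oxygen is silylated and the amine removes the adjacent methyl proton, should give the cross-conjugated 2-silyloxy diene without disturbing the geometry of the trisubstituted alkene.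

Step 8
Reactants: 14 1-bromo-2,4,5-trimethoxybenzene
Product: 15 bromoquinone 2-bromo-5-methoxy-1,4-benzoquinone
Conditions: (NH4)2Ce(NO3)6, MeCN/H2O, 0 °C → 25 °C
Reagents that add atoms: water, O
Why: Oxidative demethylation of a para-dimethoxyarene by two one-electron oxidations with water as oxygen source, where only the 2- and 5-methoxy groups are para to each other, so bromine and the surviving methoxy group must end on different double bonds.

Step 9
Reactants: 13 silyloxy diene; 15 bromoquinone
Product: 19 silyl-protected naphthoquinone 7-(tert-butyldimethylsilyloxy)-6-{2,4-dimethoxy-6-[(4-methoxy-2-oxo-2H-pyran-6-yl)methyl]benzoyl}-2-methoxy-5-methyl-1,4-naphthoquinone, via bromo cycloadduct 16 (not isolated), via dihydronaphthoquinone 17 (not isolated), via naphthalenediol 18 (not isolated)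
Conditions: toluene, 25 → 45 °C, dark; then Et3N, air, 25 °C
Reagents that add atoms: none
Why: A normal-demand Diels–Alder cycloaddition joins the diene termini C5 and C8 to the brominated double bond of 15 (bonds C4a–C5 and C8–C8a), after which Et3N removes HBr across C4a–C8a, the 5,8-dihydroquinone enolises to the naphthalene-1,4-diol and air returns it to the quinone. The closest known reaction type is the regiocontrolled cycloaddition of 2-bromo-1,4-quinones with oxygenated dienes followed by dehydrobromination. Ring A is closed as a six-membered carbocycle by [4+2] cycloaddition across the quinone C=C that becomes the ring fusion. No stereocentre remains, because the transient centres of 16 (C4a, C5, C8a) are erased by elimination and aromatisation, so endo/exo and facial selectivity do not matter. The step needs orientational control: the CH2 terminus C8, made the nucleophilic end by the C7 silyloxy group, the C6 acyl group and the C5 methyl group, should bond to the unbrominated quinone carbon because bromine steers the nucleophilic diene terminus away from the carbon that bears it, and this is expected to outweigh the opposite bias of the remote methoxy group. It also needs site selectivity for the brominated double bond, which the methoxy group secures by deactivating its own double bond as a vinylogous ester, and the (Z) geometry keeps the methyl group outward so that the s-cis diene is accessible.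

Step 10
Reactants: 19 silyl-protected naphthoquinone
Product: 20 phenol 6-{2,4-dimethoxy-6-[(4-methoxy-2-oxo-2H-pyran-6-yl)methyl]benzoyl}-7-hydroxy-2-methoxy-5-methyl-1,4-naphthoquinone
Conditions: Bu4NF, AcOH, THF, 0 °C
Reagents that add atoms: none
Why: Fluoride-induced cleavage of an aryl silyl ether, driven by the strong Si–F bond and a phenoxide stabilised by the ortho aroyl group, with acetic acid buffering to keep the medium non-basic for the methoxyquinone and the pyranone.

Step 11
Reactants: 20 phenol
Product: 21 target 6-{2,4-dihydroxy-6-[(4-hydroxy-2-oxo-2H-pyran-6-yl)methyl]benzoyl}-2,7-dihydroxy-5-methyl-1,4-naphthoquinone (CNP0141484.0)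
Conditions: BBr3 (excess), CH2Cl2, −78 °C → 25 °C; ice-water work-up
Reagents that add atoms: none
Why: Lewis-acid ether cleavage in which BBr3 binds each ether oxygen and bromide removes the methyl group by SN2 attack, the ortho methoxy and the two vinylogous esters expected to go first and the para methoxy last, with aqueous work-up hydrolysing the borates to the free hydroxyl groups.

Compound list
1 | (3,5-dimethoxyphenyl)acetic acid | COc1cc(CC(=O)O)cc(OC)c1 | starting material
2 | 2,2,6-trimethyl-4H-1,3-dioxin-4-one | CC1=CC(=O)OC(C)(C)O1 | starting material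
3 | acyl imidazole 2-(3,5-dimethoxyphenyl)-1-(1H-imidazol-1-yl)ethan-1-one, formed in the flask | COc1cc(CC(=O)n2ccnc2)cc(OC)c1 | intermediate
4 | lithium dienolate of 2, lithium 2,2-dimethyl-6-methylidene-6H-1,3-dioxin-4-olate, formed in the flask | C=C1C=C([O-])OC(C)(C)O1.[Li+] | intermediate
5 | 6-[3-(3,5-dimethoxyphenyl)-2-oxopropyl]-2,2-dimethyl-4H-1,3-dioxin-4-one | COc1cc(CC(=O)CC2=CC(=O)OC(C)(C)O2)cc(OC)c1 | intermediate
6 | acylketene 6-(3,5-dimethoxyphenyl)-3,5-dioxohex-1-en-1-one, formed in the flask | COc1cc(CC(=O)CC(=O)C=C=O)cc(OC)c1 | intermediate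
7 | 6-(3,5-dimethoxybenzyl)-4-hydroxy-2H-pyran-2-one | COc1cc(Cc2cc(O)cc(=O)o2)cc(OC)c1 | intermediate
8 | 6-(3,5-dimethoxybenzyl)-4-methoxy-2H-pyran-2-one | COc1cc(Cc2cc(OC)cc(=O)o2)cc(OC)c1 | intermediate
9 | 6-(2-acetyl-3,5-dimethoxybenzyl)-4-methoxy-2H-pyran-2-one | CC(=O)c1c(OC)cc(OC)cc1Cc1cc(OC)cc(=O)o1 | intermediate
10 | 1-{2,4-dimethoxy-6-[(4-methoxy-2-oxo-2H-pyran-6-yl)methyl]phenyl}butane-1,3-dione (drawn as the diketo form, largely enolised) | CC(=O)CC(=O)c1c(OC)cc(OC)cc1Cc1cc(OC)cc(=O)o1 | intermediate
11 | acetaldehyde | CC=O | starting material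
12 | (3Z)-3-{2,4-dimethoxy-6-[(4-methoxy-2-oxo-2H-pyran-6-yl)methyl]benzoyl}pent-3-en-2-one (methyl cis to the aroyl group) | C/C=C(/C(C)=O)C(=O)c1c(OC)cc(OC)cc1Cc1cc(OC)cc(=O)o1 | intermediate
13 | (3Z)-2-(tert-butyldimethylsilyloxy)-3-{2,4-dimethoxy-6-[(4-methoxy-2-oxo-2H-pyran-6-yl)methyl]benzoyl}penta-1,3-diene (methyl trans to the silyloxyvinyl group) | C=C(O[Si](C)(C)C(C)(C)C)/C(=C/C)C(=O)c1c(OC)cc(OC)cc1Cc1cc(OC)cc(=O)o1 | intermediate
14 | 1-bromo-2,4,5-trimethoxybenzene | COc1cc(OC)c(OC)cc1Br | starting material
15 | 2-bromo-5-methoxy-1,4-benzoquinone | COC1=CC(=O)C(Br)=CC1=O | intermediate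
16 | bromo cycloadduct 4a-bromo-7-(tert-butyldimethylsilyloxy)-6-aroyl-2-methoxy-5-methyl-4a,5,8,8a-tetrahydronaphthalene-1,4-dione, racemic, cis-fused (4a-Br and 8a-H cis), 5-methyl trans to bromine (endo adduct shown), formed in the flask | C[C@@H]1C(C(=O)c3c(OC)cc(OC)cc3Cc3cc(OC)cc(=O)o3)=C(O[Si](C)(C)C(C)(C)C)C[C@@H]2C(=O)C(OC)=CC(=O)[C@]12Br | intermediate
17 | 7-(tert-butyldimethylsilyloxy)-6-aroyl-2-methoxy-5-methyl-5,8-dihydronaphthalene-1,4-dione, racemic, formed in the flask | CC1C(C(=O)c3c(OC)cc(OC)cc3Cc3cc(OC)cc(=O)o3)=C(O[Si](C)(C)C(C)(C)C)CC2=C1C(=O)C=C(OC)C2=O | intermediate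
18 | 7-(tert-butyldimethylsilyloxy)-6-aroyl-2-methoxy-5-methylnaphthalene-1,4-diol, formed in the flask | Cc1c(C(=O)c3c(OC)cc(OC)cc3Cc3cc(OC)cc(=O)o3)c(O[Si](C)(C)C(C)(C)C)cc2c(O)c(OC)cc(O)c12 | intermediate
19 | 7-(tert-butyldimethylsilyloxy)-6-{2,4-dimethoxy-6-[(4-methoxy-2-oxo-2H-pyran-6-yl)methyl]benzoyl}-2-methoxy-5-methyl-1,4-naphthoquinone | Cc1c(C(=O)c3c(OC)cc(OC)cc3Cc3cc(OC)cc(=O)o3)c(O[Si](C)(C)C(C)(C)C)cc2c1C(=O)C=C(OC)C2=O | intermediate
20 | 6-{2,4-dimethoxy-6-[(4-methoxy-2-oxo-2H-pyran-6-yl)methyl]benzoyl}-7-hydroxy-2-methoxy-5-methyl-1,4-naphthoquinone | Cc1c(C(=O)c3c(OC)cc(OC)cc3Cc3cc(OC)cc(=O)o3)c(O)cc2c1C(=O)C=C(OC)C2=O | intermediate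
21 | 6-{2,4-dihydroxy-6-[(4-hydroxy-2-oxo-2H-pyran-6-yl)methyl]benzoyl}-2,7-dihydroxy-5-methyl-1,4-naphthoquinone (CNP0141484.0, no stereocentre) | Cc1c(C(=O)c2c(O)cc(O)cc2Cc2cc(O)cc(=O)o2)c(O)cc2c1C(=O)C=C(O)C2=O | target

In 16, 17 and 18 "aroyl" stands for the 2,4-dimethoxy-6-[(4-methoxy-2-oxo-2H-pyran-6-yl)methyl]benzoyl group of 13.

Total step count: 11. Longest linear sequence: 10 steps (steps 1 to 7 and 9 to 11); step 8 is a one-step side branch.

Steps most likely to fail

Step 9. The donor methoxy group of 15 biases the dienophile in the sense opposite to bromine, so part of the cycloaddition may run with the CH2 terminus bonding to the brominated carbon, which would place the methoxy group at C3 instead of C2. The fallback sets out from 13 and uses purchased 2,5-dibromo-1,4-benzoquinone (O=C1C=C(Br)C(=O)C=C1Br), whose two ring double bonds are equivalent and in which no oxygen donor opposes the halogen. The same sequence (toluene, 25 → 45 °C; then Et3N, air) should give 2-bromo-7-(tert-butyldimethylsilyloxy)-6-{2,4-dimethoxy-6-[(4-methoxy-2-oxo-2H-pyran-6-yl)methyl]benzoyl}-5-methyl-1,4-naphthoquinone F1. Treatment with NaOMe in MeOH/THF at 0 °C should then replace the vinylic bromine by methoxy through addition–elimination and cleave the aryl silyl ether in the same flask, which brings the route back at 20.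

Step 6. The ethylidene diketone is a strong Michael acceptor and a heterodiene, so under amine catalysis it may take up a second molecule of 10 or oligomerise, and acetaldehyde may self-condense. The fallback sets out from 10 and forms the alkene by selenoxide elimination instead of condensation. C-Ethylation (EtI, K2CO3, acetone, 50 °C) should give racemic 2-ethyl-1-{2,4-dimethoxy-6-[(4-methoxy-2-oxo-2H-pyran-6-yl)methyl]phenyl}butane-1,3-dione F2. Selenenylation at the doubly activated carbon (PhSeCl, pyridine, CH2Cl2, 0 °C) should give racemic 2-ethyl-1-{2,4-dimethoxy-6-[(4-methoxy-2-oxo-2H-pyran-6-yl)methyl]phenyl}-2-(phenylselanyl)butane-1,3-dione F3. Oxidation with mCPBA at −78 °C and warming to 0 °C should trigger syn-elimination of the selenoxide; the only β-hydrogens sit on the ethyl group, so only the ethylidene unit can form, and the route returns at 12. The alkene geometry may need equilibration with a trace of piperidinium acetate.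

Step 11. While the slowest ethers (the pyranone methyl ether and the para methoxy group of ring B) are still being cleaved, the hydroxyquinone ring may be degraded by long contact with BBr3 and HBr through bromide addition or condensation with neighbouring carbonyl groups. The fallback sets out from 20 and masks the quinone as its leuco acetate during the ether cleavage. Reductive acetylation (Zn dust, Ac2O, NaOAc, 25 → 50 °C) should give 1,4,7-triacetoxy-6-{2,4-dimethoxy-6-[(4-methoxy-2-oxo-2H-pyran-6-yl)methyl]benzoyl}-2-methoxy-5-methylnaphthalene F4. BBr3 in CH2Cl2 (−78 °C → 25 °C) should then cleave the four methyl ethers on a substrate without a quinone, giving 1,4,7-triacetoxy-6-{2,4-dihydroxy-6-[(4-hydroxy-2-oxo-2H-pyran-6-yl)methyl]benzoyl}-2-hydroxy-5-methylnaphthalene F5; any acetate lost here is of no consequence. Methanolysis of the acetates (K2CO3, MeOH, 25 °C) under air should release the 1,2,4-trihydroxynaphthalene, which autoxidises to the 2-hydroxy-1,4-naphthoquinone, so the route returns at 21.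

Further compounds
F1 | step 9 | 2-bromo-7-(tert-butyldimethylsilyloxy)-6-{2,4-dimethoxy-6-[(4-methoxy-2-oxo-2H-pyran-6-yl)methyl]benzoyl}-5-methyl-1,4-naphthoquinone | Cc1c(C(=O)c3c(OC)cc(OC)cc3Cc3cc(OC)cc(=O)o3)c(O[Si](C)(C)C(C)(C)C)cc2c1C(=O)C=C(Br)C2=O
F2 | step 6 | 2-ethyl-1-{2,4-dimethoxy-6-[(4-methoxy-2-oxo-2H-pyran-6-yl)methyl]phenyl}butane-1,3-dione, racemic | CCC(C(C)=O)C(=O)c1c(OC)cc(OC)cc1Cc1cc(OC)cc(=O)o1
F3 | step 6 | 2-ethyl-1-{2,4-dimethoxy-6-[(4-methoxy-2-oxo-2H-pyran-6-yl)methyl]phenyl}-2-(phenylselanyl)butane-1,3-dione, racemic | CCC([Se]c1ccccc1)(C(C)=O)C(=O)c1c(OC)cc(OC)cc1Cc1cc(OC)cc(=O)o1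
F4 | step 11 | 1,4,7-triacetoxy-6-{2,4-dimethoxy-6-[(4-methoxy-2-oxo-2H-pyran-6-yl)methyl]benzoyl}-2-methoxy-5-methylnaphthalene | Cc1c(C(=O)c3c(OC)cc(OC)cc3Cc3cc(OC)cc(=O)o3)c(OC(C)=O)cc2c(OC(C)=O)c(OC)cc(OC(C)=O)c12
F5 | step 11 | 1,4,7-triacetoxy-6-{2,4-dihydroxy-6-[(4-hydroxy-2-oxo-2H-pyran-6-yl)methyl]benzoyl}-2-hydroxy-5-methylnaphthalene | Cc1c(C(=O)c3c(O)cc(O)cc3Cc3cc(O)cc(=O)o3)c(OC(C)=O)cc2c(OC(C)=O)c(O)cc(OC(C)=O)c12
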